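**Synthesis proposal for CNP0078998.0: two-directional Brassard benzannulation of a diynone**

Retrosynthesis: the two O-benzyl groups are put back and the bridging CH2 is traced to a diaryl ketone. Each central ring is then cut at two ring bonds (bridge-bearing carbon to C-OH carbon, and chain-bearing carbon to its neighbouring CH), leaving a 1,9-diarylnona-3,6-diyn-5-one and two 1,3-dioxygenated butadienes.
Enabling feature: going round either central benzene ring from the carbon that holds the bridging CH2, one meets a hydroxylated carbon, a CH, a methoxylated carbon, a second CH and the carbon holding the arylethyl chain. The four-carbon run C-OH, CH, C-OMe, CH is what an oxygenated butadiene delivers; the other two ring carbons are the two carbons of an alkyne conjugated to the future bridge carbon. Because the two rings are equal and meet at that one carbon, a single ketone serves both alkynes.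
The diynone is cut at both carbonyl-alkyne bonds (a formate carbon plus two 4-arylbut-1-ynes), and each butyne at its ArCH2-CH2 bond (a vanillin-derived benzylic bromide plus a silylpropyne).
Forward: the guaiacyl rings are bought in O-benzylvanillin. The chain is joined by benzylic alkylation, twofold acetylide addition to ethyl formate and oxidation. Both resorcinol rings are then formed in one operation, the ketone is reduced to CH2 and the benzyl ethers are removed.
Stereochemistry: the target has no stereocentre and no stereogenic double bond; the ketal centres of the cycloadducts vanish on aromatization.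

Key step: step 8

Remark: the ketene acetal double bond of the Brassard diene is drawn E; its geometry has no bearing on the outcome because that carbon ends up in the aromatic ring.

**Route**

Step 1
Reactants: 1 4-benzyloxy-3-methoxybenzaldehyde (O-benzylvanillin)
Product: 2 (4-benzyloxy-3-methoxyphenyl)methanol
Conditions: NaBH4, MeOH, 0 °C to rt
Reagents that add atoms: none
Why: Hydride reduction of an aryl aldehyde with NaBH4 is fast and leaves both aryl ethers untouched.

Step 2
Reactants: 2 (4-benzyloxy-3-methoxyphenyl)methanol
Product: 3 4-benzyloxy-3-methoxybenzyl bromide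
Conditions: PBr3, Et2O, 0 °C
Reagents that add atoms: phosphorus tribromide, BrP(Br)Br
Why: Bromination of an electron-rich benzylic alcohol with PBr3 (activation as the phosphite ester, displacement by bromide) is routine, and the bromide should be used promptly in the next step.

Step 3
Reactants: 3 4-benzyloxy-3-methoxybenzyl bromide; 4 1-(trimethylsilyl)propyne
Product: 6 [4-(4-benzyloxy-3-methoxyphenyl)but-1-yn-1-yl]trimethylsilane, via 3-(trimethylsilyl)prop-2-ynyllithium 5 (not isolated)
Conditions: 4, n-BuLi, THF, −78 °C; then 3, −78 °C to rt
Reagents that add atoms: none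
Why: SN2 alkylation of the lithiated silylpropyne at its propargylic carbon by a reactive benzylic bromide, the silyl group capping the alkyne terminus and disfavouring attack through the allenyl position.

Step 4
Reactants: 6 [4-(4-benzyloxy-3-methoxyphenyl)but-1-yn-1-yl]trimethylsilane
Product: 7 4-(4-benzyloxy-3-methoxyphenyl)but-1-yne
Conditions: K2CO3, MeOH, rt
Reagents that add atoms: none
Why: Base-catalysed methanolysis of the alkynyl C-Si bond (protodesilylation) is mild and touches nothing else in the molecule.

Step 5
Reactants: 7 4-(4-benzyloxy-3-methoxyphenyl)but-1-yne (2 equiv); 8 ethyl formate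
Product: 11 1,9-bis(4-benzyloxy-3-methoxyphenyl)nona-3,6-diyn-5-ol, via lithium acetylide 9 (not isolated), via arylpentynal 10 (not isolated)
Conditions: n-BuLi, THF, −78 °C; then 8 (0.45 equiv), −78 to 0 °C; H2O
Reagents that add atoms: none
Why: Twofold 1,2-addition of a lithium acetylide to a formate ester, in which the ynal released after the first addition is more electrophilic than the formate and takes up the second acetylide to give the symmetric bis-propargylic carbinol.

Step 6
Reactants: 11 1,9-bis(4-benzyloxy-3-methoxyphenyl)nona-3,6-diyn-5-ol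
Product: 12 1,9-bis(4-benzyloxy-3-methoxyphenyl)nona-3,6-diyn-5-one
Conditions: MnO2 (activated, excess), CH2Cl2, rt
Reagents that add atoms: none
Why: MnO2 oxidation of a doubly propargylic alcohol proceeds under neutral, non-nucleophilic conditions that the electrophilic cross-conjugated diynone should tolerate.

Step 7
Reactants: 13 methyl (E)-3-methoxybut-2-enoate
Product: 15 (E)-1,3-dimethoxy-1-(trimethylsilyloxy)buta-1,3-diene (Brassard diene), via lithium dienolate 14 (not isolated)
Conditions: LDA, THF, −78 °C; then Me3SiCl, −78 °C to rt
Reagents that add atoms: chlorotrimethylsilane, C[Si](C)(C)Cl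
Why: Gamma-deprotonation of the beta-methoxy enoate to the extended dienolate and silylation at oxygen is the standard preparation of this vinylogous silyl ketene acetal, which is distilled and used fresh.

Step 8
Reactants: 12 1,9-bis(4-benzyloxy-3-methoxyphenyl)nona-3,6-diyn-5-one; 15 (E)-1,3-dimethoxy-1-(trimethylsilyloxy)buta-1,3-diene (5 equiv)
Product: 17 bis{2-hydroxy-4-methoxy-6-[2-(4-benzyloxy-3-methoxyphenyl)ethyl]phenyl}methanone, via bis-cycloadduct ketal 16 (not isolated)
Conditions: 15 (5 equiv), toluene, 25 to 90 °C; then 1 M HCl, THF, rt
Reagents that add atoms: none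
Why: Each ynone arm of 12 serves as the dienophile for one molecule of the electron-rich diene 15 in a polarized, asynchronous Diels-Alder reaction (at the stepwise extreme a Mukaiyama-Michael addition followed by closure), the nucleophilic CH2 terminus of the diene bonding to the alkyne carbon beta to the carbonyl and the ketene acetal carbon to the alpha carbon, four C-C bonds in all. The closest known reaction type is the Diels-Alder benzannulation of 1-alkoxy-1-silyloxy-3-alkoxybutadienes with acetylenic ketones and esters, which gives 2-acyl-5-alkoxyphenols; it is run here on both arms of one diynone. Each of the two six-membered rings closes by intermolecular (4+2) union of the four diene carbons with the two alkyne carbons, and the bis-adduct 16 aromatizes on acidic work-up by loss of methanol and of the silyl group from each mixed ketal carbon, the phenols ending hydrogen-bonded to the ketone. The only new stereocentres are the two ketal carbons of 16, formed without control and erased on aromatization, so no stereocentre has to be set. The step needs regioselectivity and complete twofold conversion: the first is secured by the match between the ynone polarization (electrophilic carbon bearing the arylethyl chain) and the diene polarization (nucleophilic CH2 terminus), which places OH ortho and OMe para to the carbonyl and the chain at the other ortho position; the second by the single carbonyl that activates both alkynes, the mono-adduct still being a dienyl ynone, and by the excess of diene. Holding the oxygens as silyl ketals until both alkynes are consumed keeps a free ortho-phenol from adding to a remaining ynone.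

Step 9
Reactants: 17 bis{2-hydroxy-4-methoxy-6-[2-(4-benzyloxy-3-methoxyphenyl)ethyl]phenyl}methanone
Product: 19 2,2'-methylenebis{3-[2-(4-benzyloxy-3-methoxyphenyl)ethyl]-5-methoxyphenol}, via diarylmethanol 18 (not isolated)
Conditions: Et3SiH (6 equiv), CF3CO2H, CH2Cl2, 0 °C to rt
Reagents that add atoms: none
Why: Ionic hydrogenation (Kursanov-Parnes) of a diaryl ketone, in which protonation and two hydride transfers from the silane pass through a diarylmethyl cation that is strongly stabilized by the para-methoxy and ortho-hydroxy groups of both rings, the excess silane also scavenging any benzyl cation.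

Step 10
Reactants: 19 2,2'-methylenebis{3-[2-(4-benzyloxy-3-methoxyphenyl)ethyl]-5-methoxyphenol}
Product: 20 2,2'-methylenebis{3-[2-(4-hydroxy-3-methoxyphenyl)ethyl]-5-methoxyphenol} (CNP0078998.0)
Conditions: H2 (1 atm), Pd/C, EtOAc/MeOH, rt
Reagents that add atoms: none
Why: Catalytic hydrogenolysis of the two aryl benzyl ethers over palladium on carbon under neutral conditions leaves the diarylmethane, the methyl ethers and the phenols intact.

**Compound list**

1 | 4-benzyloxy-3-methoxybenzaldehyde (O-benzylvanillin) | COc1cc(C=O)ccc1OCc1ccccc1 | starting material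
2 | (4-benzyloxy-3-methoxyphenyl)methanol | COc1cc(CO)ccc1OCc1ccccc1 | intermediate
3 | 4-benzyloxy-3-methoxybenzyl bromide | COc1cc(CBr)ccc1OCc1ccccc1 | intermediate
4 | 1-(trimethylsilyl)propyne | CC#C[Si](C)(C)C | starting material
5 | 3-(trimethylsilyl)prop-2-ynyllithium | [Li]CC#C[Si](C)(C)C | intermediate
6 | [4-(4-benzyloxy-3-methoxyphenyl)but-1-yn-1-yl]trimethylsilane | COc1cc(CCC#C[Si](C)(C)C)ccc1OCc1ccccc1 | intermediate
7 | 4-(4-benzyloxy-3-methoxyphenyl)but-1-yne | COc1cc(CCC#C)ccc1OCc1ccccc1 | intermediate
8 | ethyl formate | CCOC=O | starting material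
9 | lithium 4-(4-benzyloxy-3-methoxyphenyl)but-1-yn-1-ide (lithium acetylide of 7) | [Li]C#CCCc1ccc(OCc2ccccc2)c(OC)c1 | intermediate
10 | 5-(4-benzyloxy-3-methoxyphenyl)pent-2-ynal | COc1cc(CCC#CC=O)ccc1OCc1ccccc1 | intermediate
11 | 1,9-bis(4-benzyloxy-3-methoxyphenyl)nona-3,6-diyn-5-ol | COc1cc(CCC#CC(O)C#CCCc2ccc(OCc3ccccc3)c(OC)c2)ccc1OCc1ccccc1 | intermediate
12 | 1,9-bis(4-benzyloxy-3-methoxyphenyl)nona-3,6-diyn-5-one | COc1cc(CCC#CC(=O)C#CCCc2ccc(OCc3ccccc3)c(OC)c2)ccc1OCc1ccccc1 | intermediate
13 | methyl (E)-3-methoxybut-2-enoate | CO/C(C)=C/C(=O)OC | starting material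
14 | lithium dienolate of 13 (lithium 1,3-dimethoxybuta-1,3-dien-1-olate) | C=C(OC)/C=C(\OC)O[Li] | intermediate
15 | (E)-1,3-dimethoxy-1-(trimethylsilyloxy)buta-1,3-diene (Brassard diene) | C=C(OC)/C=C(\OC)O[Si](C)(C)C | intermediate
16 | bis{2-[2-(4-benzyloxy-3-methoxyphenyl)ethyl]-4,6-dimethoxy-6-(trimethylsilyloxy)cyclohexa-1,4-dien-1-yl}methanone (mixture of diastereomers at the two ketal carbons) | COC1=CC(OC)(O[Si](C)(C)C)C(C(=O)C2=C(CCc3ccc(OCc4ccccc4)c(OC)c3)CC(OC)=CC2(OC)O[Si](C)(C)C)=C(CCc2ccc(OCc3ccccc3)c(OC)c2)C1 | intermediate
17 | bis{2-hydroxy-4-methoxy-6-[2-(4-benzyloxy-3-methoxyphenyl)ethyl]phenyl}methanone | COc1cc(O)c(C(=O)c2c(O)cc(OC)cc2CCc2ccc(OCc3ccccc3)c(OC)c2)c(CCc2ccc(OCc3ccccc3)c(OC)c2)c1 | intermediate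
18 | bis{2-hydroxy-4-methoxy-6-[2-(4-benzyloxy-3-methoxyphenyl)ethyl]phenyl}methanol | COc1cc(O)c(C(O)c2c(O)cc(OC)cc2CCc2ccc(OCc3ccccc3)c(OC)c2)c(CCc2ccc(OCc3ccccc3)c(OC)c2)c1 | intermediate
19 | 2,2'-methylenebis{3-[2-(4-benzyloxy-3-methoxyphenyl)ethyl]-5-methoxyphenol} | COc1cc(O)c(Cc2c(O)cc(OC)cc2CCc2ccc(OCc3ccccc3)c(OC)c2)c(CCc2ccc(OCc3ccccc3)c(OC)c2)c1 | intermediate
20 | 2,2'-methylenebis{3-[2-(4-hydroxy-3-methoxyphenyl)ethyl]-5-methoxyphenol} (CNP0078998.0) | COc1cc(O)c(Cc2c(O)cc(OC)cc2CCc2ccc(O)c(OC)c2)c(CCc2ccc(O)c(OC)c2)c1 | target

**Step count**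

Total step count: 10 (nine in the main line, one for the diene).
Longest linear sequence: 9 steps (steps 1 to 6, then 8 to 10, from O-benzylvanillin).

**Steps most likely to fail**

1. Step 8 (twofold benzannulation).
What may go wrong: the second cycloaddition may lag behind the first, so that mono-annulated ynone survives to the work-up. The ortho-phenol freed there would then close onto the remaining ynone (6-endo cyclization to a chromone). The diene may also be lost by hydrolysis, and the diynone may oligomerize on prolonged heating.
Fallback: it sets out from diynone 12 and returns at benzophenone 17. Cyclohexane-1,3-dione would be silylated twice (Me3SiOTf, Et3N, Et2O, 0 °C) to 1,3-bis(trimethylsilyloxy)cyclohexa-1,3-diene F1. This s-cis-locked and therefore more reactive diene would add to both alkynes of 12 (toluene, 25 to 80 °C) with the same polarization as in step 8, giving the twofold bicyclo[2.2.2]octadiene adduct F2. On heating (xylene, about 140 °C) F2 should extrude two molecules of ethene by retro-Diels-Alder reaction (Alder-Rickert sequence), so that no methanol is released and every oxygen stays silylated in the aromatic tetrakis(trimethylsilyl) ether F3. Acidic work-up (1 M HCl, THF) would give the 2,2',4,4'-tetrahydroxybenzophenone F4. Its two para hydroxyls, which are not hydrogen-bonded to the ketone, would then be methylated selectively (MeI, K2CO3, acetone) to give 17.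

2. Step 9 (ketone to methylene).
What may go wrong: hydride transfer to the crowded, hydrogen-bonded diaryl ketone may be slow. The long-lived diarylmethyl cation could then be captured by a tethered guaiacyl ring (seven-membered Friedel-Crafts closure). The acid could also cleave benzyl ethers and re-benzylate the electron-rich rings.
Fallback: it sets out from benzophenone 17 and returns at diarylmethane 19, avoiding acid and free cations. Both phenols would be acylated (ClCO2Et, Et3N, THF, 0 °C) to the bis(ethyl carbonate) F5, in which the ketone is no longer chelated. NaBH4 in aqueous THF would reduce the ketone; the new alkoxide takes over the neighbouring carbonate, the freed phenoxide expels it, and a second hydride adds to the exocyclic carbon (ortho-quinone methide pathway), giving the diarylmethane monocarbonate F6. Aqueous NaOH in the same work-up would remove the remaining carbonate to give 19.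

3. Step 6 (oxidation to the diynone).
What may go wrong: the oxidation may stall on the MnO2 surface, or the cross-conjugated diynone may be lost during the long contact time and isolation (conjugate addition, oligomerization).
Fallback: it sets out from alkyne 7 and returns at diynone 12 without any oxidation step. The lithium acetylide 9 (n-BuLi, THF, −78 °C) would be acylated with N-methoxy-N-methylcarbamoyl chloride to the alkynyl Weinreb amide 5-(4-benzyloxy-3-methoxyphenyl)-N-methoxy-N-methylpent-2-ynamide F7. A second equivalent of 9 would add to F7 to give a chelated tetrahedral adduct, which releases 12 only on a cold acidic quench, so the diynone never meets a nucleophile.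

**Further compounds**

F1 | step 8 | 1,3-bis(trimethylsilyloxy)cyclohexa-1,3-diene | C[Si](C)(C)OC1=CC(O[Si](C)(C)C)=CCC1
F2 | step 8 | twofold bicyclo[2.2.2]octa-2,5-diene adduct of 12 with F1 (bridgehead and vinyl trimethylsilyloxy groups on each bicycle, mixture of diastereomers) | C[Si](C)(C)OC1=CC2(O[Si](C)(C)C)CCC1C(CCc1ccc(OCc3ccccc3)c(OC)c1)=C2C(=O)C1=C(CCc3ccc(OCc4ccccc4)c(OC)c3)C2CCC1(O[Si](C)(C)C)C=C2O[Si](C)(C)C
F3 | step 8 | bis{2,4-bis(trimethylsilyloxy)-6-[2-(4-benzyloxy-3-methoxyphenyl)ethyl]phenyl}methanone | C[Si](C)(C)Oc1cc(O[Si](C)(C)C)c(C(=O)c2c(O[Si](C)(C)C)cc(O[Si](C)(C)C)cc2CCc2ccc(OCc3ccccc3)c(OC)c2)c(CCc2ccc(OCc3ccccc3)c(OC)c2)c1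
F4 | step 8 | bis{2,4-dihydroxy-6-[2-(4-benzyloxy-3-methoxyphenyl)ethyl]phenyl}methanone | Oc1cc(O)c(C(=O)c2c(O)cc(O)cc2CCc2ccc(OCc3ccccc3)c(OC)c2)c(CCc2ccc(OCc3ccccc3)c(OC)c2)c1
F5 | step 9 | bis(ethyl carbonate) of 17 | CCOC(=O)Oc1cc(OC)cc(CCc2ccc(OCc3ccccc3)c(OC)c2)c1C(=O)c1c(OC(=O)OCC)cc(OC)cc1CCc1ccc(OCc2ccccc2)c(OC)c1
F6 | step 9 | mono(ethyl carbonate) of 19 | CCOC(=O)Oc1cc(OC)cc(CCc2ccc(OCc3ccccc3)c(OC)c2)c1Cc1c(O)cc(OC)cc1CCc1ccc(OCc2ccccc2)c(OC)c1
F7 | step 6 | 5-(4-benzyloxy-3-methoxyphenyl)-N-methoxy-N-methylpent-2-ynamide | COc1cc(CCC#CC(=O)N(C)OC)ccc1OCc1ccccc1
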